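**Plan**

1. Retrosynthesis: the ring B acetyl group (C-acylation) and the two MOM ethers come off first; ring B is then opened at the bond between the CH2-bearing ring carbon and the enolised carbonyl carbon next to the quaternary carbon (Dieckmann), which leads back to diketo ester 21.
2. The chain of 21 is cut between its central CH2 and the carbonyl that carries the CH2CH2-aryl group (aldol addition, then oxidation) into keto ester 7 and aldehyde 18; 18 is cut at the aryl–carbon bonds at C6 and C8 (two directed lithiations), and 7 at the bond from the quaternary carbon to the geranyl CH2.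
3. Enabling feature: in ring B the bridge CH2, the ring carbon that bears it and the adjacent ring C=O form a 3-arylpropanoyl unit; the ring CH, the next ring C=O and the quaternary carbon with its third carbonyl extend it to a 3,5-dioxo ester. The quaternary carbon has no hydrogen, so this chain has only one terminal position from which it can fold back onto the ester.
4. Forward order: pyran ring C is fused to phloroglucinol (ring A) first; the three-carbon chain (C6) and the butyryl group (C8) follow; fragment 7 is joined by aldol addition and oxidation; ring B closes in step 10; C-acetylation and removal of the MOM groups finish the route.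
5. Stereochemistry: the only stereocentre, the quaternary carbon of ring B, is set in step 2 by geranylation of a chiral enamine made from L-valine tert-butyl ester and cannot enolise afterwards; the E alkene is brought in with geranyl bromide.

Key step: step 10

Assumption (step 2): the lithiated enamine of L-valine tert-butyl ester is taken to be alkylated, in toluene with HMPA, on the face that gives the (S)-keto ester 7; if the sense proves opposite, D-valine tert-butyl ester is used and nothing else in the route changes.

**Route**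

Step 1
Reactants: 1 methyl 2-methyl-3-oxobutanoate; 2 L-valine tert-butyl ester (free base)
Product: 3 methyl (2Z)-3-{[(2S)-1-tert-butoxy-3-methyl-1-oxobutan-2-yl]amino}-2-methylbut-2-enoate
Conditions: BF3·OEt2 (cat.), toluene, reflux, Dean–Stark trap
Reagents that add atoms: none
Why: Acid-catalysed condensation of a β-keto ester with a primary amine under azeotropic removal of water (enamine formation) should give the hydrogen-bonded (Z)-β-enamino ester, which carries the valine stereocentre as the controlling element for step 2.

Step 2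
Reactants: 3 enamino ester; 4 geranyl bromide [(2E)-1-bromo-3,7-dimethylocta-2,6-diene]
Product: 7 methyl (2S,4E)-2-acetyl-2,5,9-trimethyldeca-4,8-dienoate, via lithiated enamine 5 (not isolated), via ketimine 6 (not isolated)
Conditions: LiN(i-Pr)2, toluene, −78 °C; hexamethylphosphoramide (HMPA, 1 equiv); 4, −78 to −55 °C; then aq. citric acid, THF, rt
Reagents that add atoms: water, O
Why: Auxiliary-controlled alkylation of a lithiated chiral β-enamino ester: lithium is held by the nitrogen and the valine ester carbonyl, the isopropyl group shields one face of the α-carbon, SN2 attack on the allylic bromide should therefore set the quaternary centre as (S), and mild aqueous acid hydrolyses the ketimine and returns the auxiliary.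

Step 3
Reactants: 8 phloroglucinol (threefold excess); 9 3-methylbut-2-enal
Product: 10 2,2-dimethyl-2H-chromene-5,7-diol
Conditions: pyridine, 110 °C
Reagents that add atoms: none
Why: Knoevenagel-type condensation at a ring carbon, dehydration to an ortho-quinone methide and oxa-6π electrocyclisation (chromene annulation) should give the pyran ring; the threefold symmetry of 8 leaves no regiochemical choice and its excess limits a second annulation.

Step 4
Reactants: 10 2,2-dimethyl-2H-chromene-5,7-diol
Product: 11 5,7-bis(methoxymethoxy)-2,2-dimethyl-2H-chromene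
Conditions: NaH, DMF, 0 °C; MOMCl, 0 °C to rt
Reagents that add atoms: chloromethyl methyl ether, COCCl
Why: Williamson-type O-alkylation of both phenoxides gives the bis-MOM ether, which protects the phenols against the later bases and supplies the directing groups for the two metalations.

Step 5
Reactants: 11 5,7-bis(methoxymethoxy)-2,2-dimethyl-2H-chromene; 12 oxetane
Product: 14 3-[5,7-bis(methoxymethoxy)-2,2-dimethyl-2H-chromen-6-yl]propan-1-ol, via 6-lithiochromene 13 (not isolated)
Conditions: n-BuLi (1.1 equiv), THF, 0 °C; then 12, BF3·OEt2, −78 °C; H2O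
Reagents that add atoms: none
Why: Directed ortho-metalation should take place at C6, the only position flanked by two chelating MOM ethers (the pyran oxygen is the weaker director), and the aryllithium then opens the BF3-activated oxetane by SN2 attack to give the 3-arylpropanol.

Step 6
Reactants: 14 3-[5,7-bis(methoxymethoxy)-2,2-dimethyl-2H-chromen-6-yl]propan-1-ol; 15 butanal
Product: 17 1-[6-(3-hydroxypropyl)-5,7-bis(methoxymethoxy)-2,2-dimethyl-2H-chromen-8-yl]butan-1-ol (racemic at the carbinol), via dilithiated alcohol 16 (not isolated)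
Conditions: n-BuLi (2.3 equiv), N,N,N',N'-tetramethylethylenediamine (TMEDA), THF, 0 °C; then 15, −78 °C; H2O
Reagents that add atoms: none
Why: After deprotonation of the hydroxyl, a second directed ortho-metalation can only occur at C8, the last aromatic C–H (between the 7-OMOM group and the pyran oxygen), and 1,2-addition to the aldehyde gives the carbinol, whose uncontrolled stereocentre is removed by oxidation in step 7.

Step 7
Reactants: 17 diol
Product: 18 3-[8-butanoyl-5,7-bis(methoxymethoxy)-2,2-dimethyl-2H-chromen-6-yl]propanal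
Conditions: Dess–Martin periodinane (2.6 equiv), pyridine, CH2Cl2, 0 °C to rt
Reagents that add atoms: none
Why: Dess–Martin oxidation converts the primary alcohol to the aldehyde and the benzylic secondary alcohol to the aryl ketone in one operation under buffered, non-acidic conditions that spare the MOM ethers and the chromene alkene.

Step 8
Reactants: 7 methyl (2S,4E)-2-acetyl-2,5,9-trimethyldeca-4,8-dienoate; 18 keto aldehyde
Product: 20 methyl (2S,4E)-2-{5-[8-butanoyl-5,7-bis(methoxymethoxy)-2,2-dimethyl-2H-chromen-6-yl]-3-hydroxypentanoyl}-2,5,9-trimethyldeca-4,8-dienoate (both carbinol epimers), via lithium enolate 19 (not isolated)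
Conditions: LiN(i-Pr)2 (1.2 equiv), 7 (1.25 equiv), THF, −78 °C; then 18, −78 °C; AcOH, −78 °C
Reagents that add atoms: none
Why: Aldol addition: the acetyl methyl group is the only enolisable position of 7 (the other α-carbon is quaternary), its lithium enolate adds to the aldehyde far faster than to the hindered, doubly ortho-substituted aryl ketone, the cold acidic quench prevents lactonisation of the aldolate onto the ester, and the new carbinol centre is uncontrolled because step 9 removes it.

Step 9
Reactants: 20 aldol adduct
Product: 21 methyl (2S,4E)-2-{5-[8-butanoyl-5,7-bis(methoxymethoxy)-2,2-dimethyl-2H-chromen-6-yl]-3-oxopentanoyl}-2,5,9-trimethyldeca-4,8-dienoate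
Conditions: Dess–Martin periodinane (1.2 equiv), pyridine, CH2Cl2, 0 °C
Reagents that add atoms: none
Why: Dess–Martin oxidation of a β-hydroxy ketone gives the β-diketone (largely as its enol) without touching the quaternary centre, which has no α-hydrogen and cannot epimerise.

Step 10
Reactants: 21 diketo ester
Product: 22 (4S)-2-{[8-butanoyl-5,7-bis(methoxymethoxy)-2,2-dimethyl-2H-chromen-6-yl]methyl}-4-[(2E)-3,7-dimethylocta-2,6-dien-1-yl]-3,5-dihydroxy-4-methylcyclohexa-2,5-dien-1-one (tautomer as drawn)
Conditions: LiN(i-Pr)2 (4.5 equiv), THF, −78 to 0 °C; AcOH, then pH 4 buffer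
Reagents that add atoms: none
Why: Excess amide base first forms the diketone enolate and then removes a proton from the only other α-position of that unit, the CH2 next to the ArCH2 group (the opposite flank is the quaternary carbon); this terminal carbanion adds to the methyl ester and expels methoxide, forming the bond between the bridge-bearing ring carbon and the carbonyl carbon next to the quaternary centre. The reaction is a Dieckmann (intramolecular Claisen) condensation of a 3,5-dioxo ester polyanion, modelled on the closure of 2,2-dialkyl-3,5-dioxo esters to filicinic- and syncarpic-acid-type triones and on the folding of polyketide chains to acylphloroglucinols. Ring B closes in a 6-(enolendo)-exo-trig mode. No stereocentre is formed, since the new ring carbon is enolised; the quaternary centre is carried through unchanged provided retro-Claisen cleavage is avoided, which the non-nucleophilic base and the immediate deprotonation of the acidic trione should ensure. The step needs acylation at carbon rather than lactonisation through the enolate oxygen, and closure from the bridge-side carbon rather than from the butyryl enolate; the much higher nucleophilicity of the fully formed terminal carbanion secures the first, and ring size the second, because the butyryl enolate (which also forms and is covered by the extra base) could reach the ester only through a macrocycle.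

Step 11
Reactants: 22 trione
Product: 24 (4R)-2-acetyl-6-{[8-butanoyl-5,7-bis(methoxymethoxy)-2,2-dimethyl-2H-chromen-6-yl]methyl}-4-[(2E)-3,7-dimethylocta-2,6-dien-1-yl]-3,5-dihydroxy-4-methylcyclohexa-2,5-dien-1-one, via enol acetate 23 (not isolated)
Conditions: AcOH (1.1 equiv), N,N'-dicyclohexylcarbodiimide (DCC), 4-(dimethylamino)pyridine (DMAP), CH2Cl2, rt
Reagents that add atoms: acetic acid, CC(=O)O
Why: Carbodiimide-mediated O-acetylation of the cyclic β-dicarbonyl followed by DMAP-catalysed O-to-C acyl migration (Fries-type rearrangement of an enol ester) should deliver the acetyl group to the only unsubstituted ring carbon and give the chelated β-triketone as the thermodynamic sink.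

Step 12
Reactants: 24 bis-MOM ether
Product: 25 target CNP0152509.1, (4R)-2-acetyl-6-{[8-butanoyl-5,7-dihydroxy-2,2-dimethyl-2H-chromen-6-yl]methyl}-4-[(2E)-3,7-dimethylocta-2,6-dien-1-yl]-3,5-dihydroxy-4-methylcyclohexa-2,5-dien-1-one
Conditions: HCl (1.25 M in MeOH), 0 °C to rt
Reagents that add atoms: none
Why: Acid-catalysed acetal exchange (methanolysis of the MOM ethers) frees both phenols, and dilute acid at low temperature should leave the trisubstituted alkenes, the chromene and the enolised triketone untouched.

**Compound list**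

1 | methyl 2-methyl-3-oxobutanoate | CC(=O)C(C)C(=O)OC | starting material
2 | L-valine tert-butyl ester, tert-butyl (2S)-2-amino-3-methylbutanoate | CC(C)[C@H](N)C(=O)OC(C)(C)C | starting material
3 | methyl (2Z)-3-{[(2S)-1-tert-butoxy-3-methyl-1-oxobutan-2-yl]amino}-2-methylbut-2-enoate | COC(=O)/C(C)=C(/C)N[C@@H](C(C)C)C(=O)OC(C)(C)C | intermediate
4 | geranyl bromide, (2E)-1-bromo-3,7-dimethylocta-2,6-diene | BrC/C=C(\C)CCC=C(C)C | starting material
5 | N-lithio derivative of 3 (lithiated enamine, not isolated) | COC(=O)/C(C)=C(/C)N([Li])[C@@H](C(C)C)C(=O)OC(C)(C)C | intermediate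
6 | methyl (2S,4E)-2-{N-[(2S)-1-tert-butoxy-3-methyl-1-oxobutan-2-yl]ethanimidoyl}-2,5,9-trimethyldeca-4,8-dienoate (ketimine, not isolated) | COC(=O)[C@@](C)(C/C=C(\C)CCC=C(C)C)C(C)=N[C@@H](C(C)C)C(=O)OC(C)(C)C | intermediate
7 | methyl (2S,4E)-2-acetyl-2,5,9-trimethyldeca-4,8-dienoate | CC(=O)[C@](C)(C/C=C(\C)CCC=C(C)C)C(=O)OC | intermediate
8 | phloroglucinol | Oc1cc(O)cc(O)c1 | starting material
9 | 3-methylbut-2-enal | CC(C)=CC=O | starting material
10 | 2,2-dimethyl-2H-chromene-5,7-diol | CC1(C)C=Cc2c(O)cc(O)cc2O1 | intermediate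
11 | 5,7-bis(methoxymethoxy)-2,2-dimethyl-2H-chromene | CC1(C)C=Cc2c(OCOC)cc(OCOC)cc2O1 | intermediate
12 | oxetane | C1COC1 | starting material
13 | [5,7-bis(methoxymethoxy)-2,2-dimethyl-2H-chromen-6-yl]lithium (not isolated) | CC1(C)C=Cc2c(OCOC)c([Li])c(OCOC)cc2O1 | intermediate
14 | 3-[5,7-bis(methoxymethoxy)-2,2-dimethyl-2H-chromen-6-yl]propan-1-ol | CC1(C)C=Cc2c(OCOC)c(CCCO)c(OCOC)cc2O1 | intermediate
15 | butanal | CCCC=O | starting material
16 | lithium alkoxide of 14 lithiated at C8 (not isolated) | CC1(C)C=Cc2c(OCOC)c(CCCO[Li])c(OCOC)c([Li])c2O1 | intermediate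
17 | 1-[6-(3-hydroxypropyl)-5,7-bis(methoxymethoxy)-2,2-dimethyl-2H-chromen-8-yl]butan-1-ol (racemic carbinol) | CCCC(O)c1c(OCOC)c(CCCO)c(OCOC)c2c1OC(C)(C)C=C2 | intermediate
18 | 3-[8-butanoyl-5,7-bis(methoxymethoxy)-2,2-dimethyl-2H-chromen-6-yl]propanal | CCCC(=O)c1c(OCOC)c(CCC=O)c(OCOC)c2c1OC(C)(C)C=C2 | intermediate
19 | lithium enolate of 7 at the acetyl group (not isolated) | [Li]OC(=C)[C@](C)(C/C=C(\C)CCC=C(C)C)C(=O)OC | intermediate
20 | methyl (2S,4E)-2-{5-[8-butanoyl-5,7-bis(methoxymethoxy)-2,2-dimethyl-2H-chromen-6-yl]-3-hydroxypentanoyl}-2,5,9-trimethyldeca-4,8-dienoate (carbinol epimers) | CCCC(=O)c1c(OCOC)c(CCC(O)CC(=O)[C@](C)(C/C=C(\C)CCC=C(C)C)C(=O)OC)c(OCOC)c2c1OC(C)(C)C=C2 | intermediate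
21 | methyl (2S,4E)-2-{5-[8-butanoyl-5,7-bis(methoxymethoxy)-2,2-dimethyl-2H-chromen-6-yl]-3-oxopentanoyl}-2,5,9-trimethyldeca-4,8-dienoate | CCCC(=O)c1c(OCOC)c(CCC(=O)CC(=O)[C@](C)(C/C=C(\C)CCC=C(C)C)C(=O)OC)c(OCOC)c2c1OC(C)(C)C=C2 | intermediate
22 | (4S)-2-{[8-butanoyl-5,7-bis(methoxymethoxy)-2,2-dimethyl-2H-chromen-6-yl]methyl}-4-[(2E)-3,7-dimethylocta-2,6-dien-1-yl]-3,5-dihydroxy-4-methylcyclohexa-2,5-dien-1-one (tautomer as drawn) | CCCC(=O)c1c(OCOC)c(CC2=C(O)[C@@](C)(C/C=C(\C)CCC=C(C)C)C(O)=CC2=O)c(OCOC)c2c1OC(C)(C)C=C2 | intermediate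
23 | enol acetate of 22 at the ring oxygen between the quaternary carbon and the free ring CH (not isolated) | CCCC(=O)c1c(OCOC)c(CC2=C(O)[C@@](C)(C/C=C(\C)CCC=C(C)C)C(OC(C)=O)=CC2=O)c(OCOC)c2c1OC(C)(C)C=C2 | intermediate
24 | (4R)-2-acetyl-6-{[8-butanoyl-5,7-bis(methoxymethoxy)-2,2-dimethyl-2H-chromen-6-yl]methyl}-4-[(2E)-3,7-dimethylocta-2,6-dien-1-yl]-3,5-dihydroxy-4-methylcyclohexa-2,5-dien-1-one (descriptor differs from 22 only because the ranking of the two ring branches changes; no bond at the stereocentre is touched) | CCCC(=O)c1c(OCOC)c(CC2=C(O)[C@@](C)(C/C=C(\C)CCC=C(C)C)C(O)=C(C(C)=O)C2=O)c(OCOC)c2c1OC(C)(C)C=C2 | intermediate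
25 | CNP0152509.1, (4R)-2-acetyl-6-{[8-butanoyl-5,7-dihydroxy-2,2-dimethyl-2H-chromen-6-yl]methyl}-4-[(2E)-3,7-dimethylocta-2,6-dien-1-yl]-3,5-dihydroxy-4-methylcyclohexa-2,5-dien-1-one | CCCC(=O)c1c(O)c(CC2=C(O)[C@@](C)(C/C=C(\C)CCC=C(C)C)C(O)=C(C(C)=O)C2=O)c(O)c2c1OC(C)(C)C=C2 | target

**Step count and risks**

Total steps: 12. Longest linear sequence: 10 steps (steps 3 to 12, from phloroglucinol 8); the two-step branch to 7 joins at step 8.

Step 10 (key step). What may go wrong: with three acidic sites the polyanion may not form completely, so that on warming the diketone monoenolate lactonises onto the ester through oxygen, or liberated methoxide cleaves the quaternary β-keto ester by retro-Claisen reaction. The fallback carries C8 at the carbinol oxidation level, so that only the classical two-charge diketone dianion is needed. It sets out from diol 17. PhI(OAc)2 with catalytic 2,2,6,6-tetramethylpiperidin-1-oxyl should oxidise only the primary alcohol and give 3-[8-(1-hydroxybutyl)-5,7-bis(methoxymethoxy)-2,2-dimethyl-2H-chromen-6-yl]propanal F1. tert-Butyldimethylsilyl triflate and 2,6-lutidine give its silyl ether F2. Aldol addition of enolate 19 gives the β-hydroxy ketone F3, and Dess–Martin oxidation the silyl-protected diketo ester F4. LiN(i-Pr)2 (2.5 equiv) in THF then closes ring B through the same bond to the silyl-protected trione F5. Bu4NF frees the benzylic carbinol F6, and MnO2 oxidises it to the butyryl ketone, coming back to the route at 22.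

Step 5. What may go wrong: metalation may occur at C8 (between the 7-OMOM group and the pyran oxygen) as well as at C6, so that the chain and later the butyryl group are placed in part on the wrong carbons. The fallback fixes the regiochemistry by chelation instead of by competing directing groups. It sets out from phloroglucinol 8. Friedel–Crafts acylation with butanoyl chloride and AlCl3 gives 1-(2,4,6-trihydroxyphenyl)butan-1-one F7. MOMCl with i-Pr2NEt protects all but the hydrogen-bonded hydroxyl and gives 1-[2-hydroxy-4,6-bis(methoxymethoxy)phenyl]butan-1-one F8. Annulation with 9 (ethylenediammonium diacetate, xylene, 140 °C) can use only that free hydroxyl and gives 1-[5,7-bis(methoxymethoxy)-2,2-dimethyl-2H-chromen-8-yl]butan-1-one F9. NaBH4 reduces the ketone to 1-[5,7-bis(methoxymethoxy)-2,2-dimethyl-2H-chromen-8-yl]butan-1-ol F10. n-BuLi (2.2 equiv) metalates the single remaining ring C–H to the C6-lithiated lithium alkoxide F11, and oxetane 12 with BF3·OEt2 then gives diol 17, where the route is rejoined.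

Step 2. What may go wrong: facial selectivity in the alkylation of the open-chain lithiated enamine may be poor if the chelate that fixes its geometry is not maintained, giving keto ester of low enantiomeric purity. The fallback replaces auxiliary control by resolution. It sets out from 1 and 4: K2CO3 in refluxing acetone alkylates 1 directly to racemic methyl (4E)-2-acetyl-2,5,9-trimethyldeca-4,8-dienoate F12. Preparative chromatography on a chiral stationary phase separates the (S)-enantiomer, which is 7, from methyl (2R,4E)-2-acetyl-2,5,9-trimethyldeca-4,8-dienoate F13, which is set aside; the route is rejoined at 7.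

**Further compounds**

F1 | step 10 | 3-[8-(1-hydroxybutyl)-5,7-bis(methoxymethoxy)-2,2-dimethyl-2H-chromen-6-yl]propanal | CCCC(O)c1c(OCOC)c(CCC=O)c(OCOC)c2c1OC(C)(C)C=C2
F2 | step 10 | 3-[8-{1-[(tert-butyldimethylsilyl)oxy]butyl}-5,7-bis(methoxymethoxy)-2,2-dimethyl-2H-chromen-6-yl]propanal | CCCC(O[Si](C)(C)C(C)(C)C)c1c(OCOC)c(CCC=O)c(OCOC)c2c1OC(C)(C)C=C2
F3 | step 10 | silyl-protected aldol adduct, methyl (2S,4E)-2-{5-[8-{1-[(tert-butyldimethylsilyl)oxy]butyl}-5,7-bis(methoxymethoxy)-2,2-dimethyl-2H-chromen-6-yl]-3-hydroxypentanoyl}-2,5,9-trimethyldeca-4,8-dienoate | CCCC(O[Si](C)(C)C(C)(C)C)c1c(OCOC)c(CCC(O)CC(=O)[C@](C)(C/C=C(\C)CCC=C(C)C)C(=O)OC)c(OCOC)c2c1OC(C)(C)C=C2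
F4 | step 10 | silyl-protected diketo ester, the 3-oxo analogue of F3 | CCCC(O[Si](C)(C)C(C)(C)C)c1c(OCOC)c(CCC(=O)CC(=O)[C@](C)(C/C=C(\C)CCC=C(C)C)C(=O)OC)c(OCOC)c2c1OC(C)(C)C=C2
F5 | step 10 | silyl-protected trione, analogue of 22 with 1-[(tert-butyldimethylsilyl)oxy]butyl at C8 | CCCC(O[Si](C)(C)C(C)(C)C)c1c(OCOC)c(CC2=C(O)[C@@](C)(C/C=C(\C)CCC=C(C)C)C(O)=CC2=O)c(OCOC)c2c1OC(C)(C)C=C2
F6 | step 10 | trione carbinol, analogue of 22 with 1-hydroxybutyl at C8 | CCCC(O)c1c(OCOC)c(CC2=C(O)[C@@](C)(C/C=C(\C)CCC=C(C)C)C(O)=CC2=O)c(OCOC)c2c1OC(C)(C)C=C2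
F7 | step 5 | 1-(2,4,6-trihydroxyphenyl)butan-1-one | CCCC(=O)c1c(O)cc(O)cc1O
F8 | step 5 | 1-[2-hydroxy-4,6-bis(methoxymethoxy)phenyl]butan-1-one | CCCC(=O)c1c(O)cc(OCOC)cc1OCOC
F9 | step 5 | 1-[5,7-bis(methoxymethoxy)-2,2-dimethyl-2H-chromen-8-yl]butan-1-one | CCCC(=O)c1c(OCOC)cc(OCOC)c2c1OC(C)(C)C=C2
F10 | step 5 | 1-[5,7-bis(methoxymethoxy)-2,2-dimethyl-2H-chromen-8-yl]butan-1-ol | CCCC(O)c1c(OCOC)cc(OCOC)c2c1OC(C)(C)C=C2
F11 | step 5 | lithium alkoxide of F10 lithiated at C6 (not isolated) | CCCC(O[Li])c1c(OCOC)c([Li])c(OCOC)c2c1OC(C)(C)C=C2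
F12 | step 2 | racemic methyl (4E)-2-acetyl-2,5,9-trimethyldeca-4,8-dienoate | CC(=O)C(C)(C/C=C(\C)CCC=C(C)C)C(=O)OC
F13 | step 2 | methyl (2R,4E)-2-acetyl-2,5,9-trimethyldeca-4,8-dienoate | CC(=O)[C@@](C)(C/C=C(\C)CCC=C(C)C)C(=O)OC
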